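**Strategy.** Everything rests on disconnecting C9 (ring B) from C11 (side chain). C9 sits next to C8, whose exocyclic methylene is a masked ketone, and C11 is allylic to the C12=C13 double bond of the alkylidene butenolide; the bond is therefore that of an α-allylated ketone. A palladium-catalysed decarboxylative allylation makes it in one operation: in the precursor the butenolide allylic alcohol is esterified to a carboxyl on C9 of an 8-oxodecalin; ionisation, loss of CO2 and recombination at C11 give the C9–C11 bond regiospecifically, the carboxyl serving as traceless tether. The decalin arises by epoxide-initiated polyene cyclisation terminated by the same β-keto ester.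

Key step: step 13

Remark: C1–C20 are the labdane positions of the target and are used for all intermediates; compounds 1, 4, 9, 14 and 18 are taken as commercially available.

**Decalin part**

Step 1
Reactants: 1 geranyl chloride
Product: 3 (4E)-6-chloro-4-methylhex-4-enal, via 6,7-epoxygeranyl chloride 2 (not isolated)
Conditions: mCPBA, CH2Cl2, 0 °C; then H5IO6, THF/Et2O, 0 °C
Reagents that add atoms: meta-chloroperoxybenzoic acid, O=C(OO)c1cccc(Cl)c1
Why: Prilezhaev epoxidation should take the electron-rich distal trisubstituted olefin in preference to the olefin deactivated by the allylic chloride, and periodic acid should cleave the epoxide through its diol (Malaprade-type cleavage) to the aldehyde (C3) and acetone.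

Step 2
Reactants: 3 (4E)-6-chloro-4-methylhex-4-enal; 4 ethyl 2-[bis(2,2,2-trifluoroethoxy)phosphoryl]propanoate
Product: 5 ethyl (2Z,6E)-8-chloro-2,6-dimethylocta-2,6-dienoate
Conditions: KN(SiMe3)2, 18-crown-6, THF, −78 °C
Reagents that add atoms: none
Why: The Still–Gennari variant of the Horner–Wadsworth–Emmons olefination should give the Z-trisubstituted enoate under kinetic control, which puts the future C19 carbon cis to the chain at the C3=C4 olefin.

Step 3
Reactants: 5 ethyl (2Z,6E)-8-chloro-2,6-dimethylocta-2,6-dienoate
Product: 6 (2Z,6E)-8-chloro-2,6-dimethylocta-2,6-dien-1-ol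
Conditions: iBu2AlH, CH2Cl2, −78 °C
Reagents that add atoms: none
Why: 1,2-Reduction of the enoate by the aluminium hydride should give the allylic alcohol with retention of both olefin geometries, the allylic chloride being inert at this temperature.

Step 4
Reactants: 6 (2Z,6E)-8-chloro-2,6-dimethylocta-2,6-dien-1-ol
Product: 7 [(2S,3R)-3-[(3E)-5-chloro-3-methylpent-3-en-1-yl]-2-methyloxiran-2-yl]methanol
Conditions: Ti(OiPr)4, L-(+)-diethyl tartrate, tBuOOH, 4 Å molecular sieves, CH2Cl2, −20 °C
Reagents that add atoms: tert-butyl hydroperoxide, CC(C)(C)OO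
Why: Sharpless asymmetric epoxidation with the L-(+)-tartrate ligand should deliver oxygen to the face of the Z-allylic alcohol that gives the (2S,3R)-epoxy alcohol, which fixes C3 and, by syn addition, the relative configuration at C4.

Step 5
Reactants: 7 (2S,3R)-epoxy alcohol
Product: 8 tert-butyl{[(2S,3R)-3-[(3E)-5-chloro-3-methylpent-3-en-1-yl]-2-methyloxiran-2-yl]methoxy}dimethylsilane
Conditions: TBSCl, imidazole, CH2Cl2, 0 °C to rt
Reagents that add atoms: tert-butyldimethylsilyl chloride, CC(C)(C)[Si](C)(C)Cl
Why: Imidazole-promoted silylation of the primary alcohol should block Payne rearrangement in the basic step 6 and chelation of the Lewis acid in step 7, with no stereocentre affected.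

Step 6
Reactants: 8 silyl-protected epoxy chloride; 9 methyl acetoacetate
Product: 10 methyl (6E)-9-[(2R,3S)-3-{[(tert-butyldimethylsilyl)oxy]methyl}-3-methyloxiran-2-yl]-7-methyl-3-oxonon-6-enoate
Conditions: 9, LiN(iPr)2 (2 equiv), THF, 0 °C; then 8, −78 to 0 °C
Reagents that add atoms: none
Why: γ-Alkylation of the acetoacetate dianion by direct SN2 substitution at the primary allylic chloride should join C6 to C7 without allylic transposition, the trisubstituted epoxide being inert to the dianion at low temperature and no stereocentre being formed.

Step 7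
Reactants: 10 epoxy β-keto ester
Product: 11 methyl 5-{[(tert-butyldimethylsilyl)oxy]methyl}-6-hydroxy-5,8a-dimethyl-2-oxodecahydronaphthalene-1-carboxylate (trans-fused; C3 OH equatorial; C4 CH2OTBS axial and cis to the C10 methyl; C9 CO2Me equatorial; C3, C4, C5 and C10 as in andrographolide)
Conditions: MeAlCl2 (3 equiv), CH2Cl2, −78 °C; aqueous work-up
Reagents that add atoms: none
Why: In this epoxide-initiated cation–olefin bicyclisation (Stork–Eschenmoser chair–chair folding) the aluminium Lewis acid should open the epoxide at the more substituted C4 and turn the β-keto ester into a chelated enolate that traps the C10 cation through carbon C9, so that C3 keeps the epoxide configuration, inversion at C4 places the CH2OTBS group axial, the E olefin gives the trans ring fusion with the C10 methyl anti to H5, and the C9 ester settles equatorial.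

Step 8
Reactants: 11 bicyclic hydroxy β-keto ester
Product: 13 methyl 3,19-O-isopropylidene-3,19-dihydroxy-8-oxo β-keto ester (the 1,3-dioxane acetal of 12), via 3,19-diol 12 (not isolated)
Conditions: p-TsOH (cat.), MeOH, rt; then 2,2-dimethoxypropane, acetone, rt
Reagents that add atoms: 2,2-dimethoxypropane, COC(C)(C)OC
Why: Acidic methanolysis should remove the primary silyl ether and transacetalisation should then tie the cis-disposed C3 and C19 hydroxyls into a six-membered acetonide, which masks both alcohols for the ester exchange without touching a stereocentre.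

**Butenolide part**

Step 9
Reactants: 14 (S)-3-hydroxy-γ-butyrolactone [(4S)-4-hydroxyoxolan-2-one]
Product: 15 (4S)-4-(triethylsilyloxy)oxolan-2-one
Conditions: Et3SiCl, imidazole, CH2Cl2, 0 °C
Reagents that add atoms: chlorotriethylsilane, CC[Si](Cl)(CC)CC
Why: Silylation of the secondary alcohol (the future C14 hydroxyl, taken from the chiral pool) should keep it from reacting at phosphorus in step 10 and as a second acyl acceptor in step 12.

Step 10
Reactants: 15 (4S)-4-(triethylsilyloxy)oxolan-2-one
Product: 17 diethyl [(4R)-2-oxo-4-(triethylsilyloxy)oxolan-3-yl]phosphonate (same spatial arrangement at C14 as in 14; mixture at C13), via phosphonite 16 (not isolated)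
Conditions: LiN(iPr)2, THF, −78 °C; (EtO)2PCl, −78 °C to rt; then air
Reagents that add atoms: diethyl chlorophosphite, CCOP(Cl)OCC; dioxygen, O=O
Why: The lithium enolate of the lactone, kept cold to suppress β-elimination of the silyloxy group, should be trapped at carbon by the trivalent phosphorus chloride (enolate C-phosphinylation) and the phosphonite oxidised by air to the phosphonate, the new C13 centre being destroyed in step 11.

Step 11
Reactants: 17 lactone phosphonate; 18 glycolaldehyde dimer (1,4-dioxane-2,5-diol)
Product: 19 (3E,4S)-3-(2-hydroxyethylidene)-4-(triethylsilyloxy)oxolan-2-one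
Conditions: LiCl, DBU, MeCN, 0 °C to rt
Reagents that add atoms: none
Why: Horner–Wadsworth–Emmons olefination under Masamune–Roush conditions with glycolaldehyde released from its dimer should favour the E-alkylidene lactone (C11 anti to the lactone carbonyl), any Z isomer being removable by chromatography and C14 being untouched.

**Union and endgame**

Step 12
Reactants: 13 acetonide β-keto methyl ester; 19 butenolide allylic alcohol
Product: 20 (2E)-2-[(4S)-2-oxo-4-(triethylsilyloxy)oxolan-3-ylidene]ethyl ester corresponding to 13 (C9–CO–O–C11 tether)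
Conditions: DMAP (0.3 equiv), 4 Å molecular sieves, toluene, 100 °C
Reagents that add atoms: none
Why: DMAP-catalysed transesterification is specific for the enolisable β-keto ester and is driven by removal of methanol on the sieves, so the lactone, the silyl ether and the acetonide should survive and no stereocentre changes.

Step 13
Reactants: 20 allyl β-keto ester
Product: 22 8-oxo-17-nor-andrographolide 3,19-acetonide 14-O-triethylsilyl ether (C9 side chain equatorial as in the target), via C9-epimeric ketone 21 (not isolated)
Conditions: Pd(PPh3)4 (5 mol%), THF, 40 °C; then DBU (0.2 equiv), rt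
Reagents that add atoms: none
Why: Zerovalent palladium should ionise the allylic C11–O bond of 20 to a π-allylpalladium carboxylate, the β-keto carboxylate should lose CO2 to give the C8/C9 enolate only, and the enolate carbon C9 should bond to C11, the unsubstituted allyl terminus remote from the lactone carbonyl, which restores the conjugated C12=C13 alkylidene lactone. The closest known reaction type is the Tsuji–Saegusa decarboxylative allylation of allyl β-keto esters (palladium-catalysed Carroll rearrangement). No ring is closed. The new stereocentre C9 is α to the C8 ketone and is set under thermodynamic control: DBU equilibrates the axial epimer 21, formed where the enolate is allylated anti to the axial C10 methyl, to 22 with the side chain equatorial. The step needs site selectivity (C9 over C7), secured by the position of the carboxyl; regioselectivity in the allyl unit (C11 over C13), secured by sterics and by conjugation in the product; and retention of the E geometry, which depends on collapse of the ion pair being faster than syn–anti interconversion of the allyl complex.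

Step 14
Reactants: 22 C8 ketone
Product: 23 andrographolide 3,19-acetonide 14-O-triethylsilyl ether
Conditions: CH2Br2, Zn, TiCl4, THF/CH2Cl2, 0 °C to rt
Reagents that add atoms: dibromomethane, BrCBr
Why: Takai–Lombardo methylenation transfers CH2 from a non-basic zinc–titanium reagent to ketones but not to lactones, so the C8 methylene (C17) should be installed without epimerising C9 and without attack on the alkylidene lactone.

Step 15
Reactants: 23 protected andrographolide
Product: 24 andrographolide
Conditions: AcOH/H2O (7:3), rt
Reagents that add atoms: none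
Why: Mild aqueous acid should hydrolyse the 1,3-dioxane acetal and the triethylsilyl ether in one operation without ionising the allylic C14 alcohol or isomerising the exocyclic olefin, no stereocentre being touched.

**Compound list**

1 | geranyl chloride [(2E)-1-chloro-3,7-dimethylocta-2,6-diene] | CC(C)=CCC/C(C)=C/CCl | starting material
2 | 6,7-epoxygeranyl chloride (racemic at the epoxide) | CC1(C)OC1CC/C(C)=C/CCl | intermediate
3 | (4E)-6-chloro-4-methylhex-4-enal | O=CCC/C(C)=C/CCl | intermediate
4 | ethyl 2-[bis(2,2,2-trifluoroethoxy)phosphoryl]propanoate | CCOC(=O)C(C)P(=O)(OCC(F)(F)F)OCC(F)(F)F | starting material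
5 | ethyl (2Z,6E)-8-chloro-2,6-dimethylocta-2,6-dienoate | CCOC(=O)/C(C)=C\CC/C(C)=C/CCl | intermediate
6 | (2Z,6E)-8-chloro-2,6-dimethylocta-2,6-dien-1-ol | OC/C(C)=C\CC/C(C)=C/CCl | intermediate
7 | [(2S,3R)-3-[(3E)-5-chloro-3-methylpent-3-en-1-yl]-2-methyloxiran-2-yl]methanol | ClC/C=C(\C)CC[C@H]1O[C@@]1(C)CO | intermediate
8 | tert-butyl{[(2S,3R)-3-[(3E)-5-chloro-3-methylpent-3-en-1-yl]-2-methyloxiran-2-yl]methoxy}dimethylsilane | ClC/C=C(\C)CC[C@H]1O[C@@]1(C)CO[Si](C)(C)C(C)(C)C | intermediate
9 | methyl acetoacetate | COC(=O)CC(C)=O | starting material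
10 | methyl (6E)-9-[(2R,3S)-3-{[(tert-butyldimethylsilyl)oxy]methyl}-3-methyloxiran-2-yl]-7-methyl-3-oxonon-6-enoate | COC(=O)CC(=O)CC/C=C(\C)CC[C@H]1O[C@@]1(C)CO[Si](C)(C)C(C)(C)C | intermediate
11 | trans-decalin β-keto ester: C3 OH (equatorial), C4 CH3/CH2OTBS (axial), C10 CH3, C8 ketone, C9 CO2Me (equatorial) | O=C1CC[C@@H]2[C@](C)(CO[Si](C)(C)C(C)(C)C)[C@H](O)CC[C@@]2(C)[C@@H]1C(=O)OC | intermediate
12 | 3,19-diol of the same β-keto ester | O=C1CC[C@@H]2[C@](C)(CO)[C@H](O)CC[C@@]2(C)[C@@H]1C(=O)OC | intermediate
13 | 3,19-O-isopropylidene β-keto methyl ester | O=C1CC[C@@H]2[C@](C)(CO3)[C@H](OC3(C)C)CC[C@@]2(C)[C@@H]1C(=O)OC | intermediate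
14 | (S)-3-hydroxy-γ-butyrolactone [(4S)-4-hydroxyoxolan-2-one] | O=C1C[C@H](O)CO1 | starting material
15 | (4S)-4-(triethylsilyloxy)oxolan-2-one | O=C1C[C@H](O[Si](CC)(CC)CC)CO1 | intermediate
16 | diethyl [(4R)-2-oxo-4-(triethylsilyloxy)oxolan-3-yl]phosphonite (C13 mixture) | CCOP(OCC)C1C(=O)OC[C@H]1O[Si](CC)(CC)CC | intermediate
17 | diethyl [(4R)-2-oxo-4-(triethylsilyloxy)oxolan-3-yl]phosphonate (C13 mixture) | CCOP(=O)(OCC)C1C(=O)OC[C@H]1O[Si](CC)(CC)CC | intermediate
18 | glycolaldehyde dimer (1,4-dioxane-2,5-diol) | OC1COC(O)CO1 | starting material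
19 | (3E,4S)-3-(2-hydroxyethylidene)-4-(triethylsilyloxy)oxolan-2-one | OC/C=C1/C(=O)OC[C@H]1O[Si](CC)(CC)CC | intermediate
20 | (2E)-2-[(4S)-2-oxo-4-(triethylsilyloxy)oxolan-3-ylidene]ethyl 3,19-O-isopropylidene β-keto ester | O=C1CC[C@@H]2[C@](C)(CO3)[C@H](OC3(C)C)CC[C@@]2(C)[C@@H]1C(=O)OC/C=C1/C(=O)OC[C@H]1O[Si](CC)(CC)CC | intermediate
21 | C9 epimer of 22 (side chain axial, anti to the C10 methyl) | O=C1CC[C@@H]2[C@](C)(CO3)[C@H](OC3(C)C)CC[C@@]2(C)[C@H]1C/C=C1/C(=O)OC[C@H]1O[Si](CC)(CC)CC | intermediate
22 | 8-oxo-17-nor-andrographolide 3,19-acetonide 14-O-triethylsilyl ether | O=C1CC[C@@H]2[C@](C)(CO3)[C@H](OC3(C)C)CC[C@@]2(C)[C@@H]1C/C=C1/C(=O)OC[C@H]1O[Si](CC)(CC)CC | intermediate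
23 | andrographolide 3,19-acetonide 14-O-triethylsilyl ether | C=C1CC[C@@H]2[C@](C)(CO3)[C@H](OC3(C)C)CC[C@@]2(C)[C@@H]1C/C=C1/C(=O)OC[C@H]1O[Si](CC)(CC)CC | intermediate
24 | andrographolide | C=C1CC[C@@H]2[C@](C)(CO)[C@H](O)CC[C@@]2(C)[C@@H]1C/C=C1/C(=O)OC[C@H]1O | target

**Step count and risks**

Total: 15 steps. Longest linear sequence: 12 steps (steps 1–8 and 12–15, from geranyl chloride).

Steps most likely to fail:

Step 13 (key step). What may go wrong: geometric scrambling of the C12=C13 olefin through syn–anti interconversion of the allylpalladium intermediate; protonation of the enolate in place of allylation; a second allylation at C9; elimination of the C14 silyloxy group or incomplete equilibration at C9 during the DBU treatment. The fallback sets out from 19 and 13 and comes back at 22. Alcohol 19 is converted with CBr4/PPh3 (Appel reaction) into the allylic bromide (3E,4S)-3-(2-bromoethylidene)-4-(triethylsilyloxy)oxolan-2-one F1. The caesium enolate of 13 (Cs2CO3, MeCN) is then C-alkylated by F1 in a direct substitution that cannot scramble the olefin, giving the C9-quaternary keto ester F2. Krapcho demethoxycarbonylation (LiCl, wet DMSO, 130 °C), with protonation of the enol anti to the C10 methyl, should deliver 22.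

Step 7. What may go wrong: Lewis-acid-induced 1,2-hydride shift of the epoxide to a ketone, opening at C3 instead of C4 under the inductive pull of the silyloxymethyl group, arrest after the first ring, trapping of the C10 cation through oxygen instead of carbon, or loss of the silyl ether. The fallback sets out from 10 and comes back at 11. The terminating nucleophile is changed to a preformed enol ether: NaH then TBSCl gives the silyl enol ether methyl (2Z,6E)-3-(tert-butyldimethylsilyloxy)dienoate F3, which is cyclised with MeAlCl2 as an enol-silyl-ether-terminated cation–olefin cyclisation and gives 11 on aqueous work-up.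

Step 14. What may go wrong: slow methylene transfer to the hindered C8 carbonyl, Lewis-acid-induced ionisation at the allylic C14 ether or cleavage of the acetal before the ketone has reacted, and competing reaction at the lactone. The fallback sets out from 22 and comes back at 24. In a Peterson olefination, Me3SiCH2Li/CeCl3 (THF, −78 °C) adds to the C8 ketone to give the β-hydroxysilane F4 (either C8 epimer). Aqueous HF in MeCN then effects the acid-promoted elimination to the exocyclic olefin and removes the silyl ether and the acetal in the same operation.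

**Further compounds**

F1 | step 13 | (3E,4S)-3-(2-bromoethylidene)-4-(triethylsilyloxy)oxolan-2-one | BrC/C=C1/C(=O)OC[C@H]1O[Si](CC)(CC)CC
F2 | step 13 | methyl 3,19-O-isopropylidene-8-oxo C9-carboxylate carrying the butenolide side chain on C9 (side chain anti to the C10 methyl) | O=C1CC[C@@H]2[C@](C)(CO3)[C@H](OC3(C)C)CC[C@@]2(C)[C@]1(C/C=C1/C(=O)OC[C@H]1O[Si](CC)(CC)CC)C(=O)OC
F3 | step 7 | methyl (2Z,6E)-3-(tert-butyldimethylsilyloxy)-9-[(2R,3S)-3-{[(tert-butyldimethylsilyl)oxy]methyl}-3-methyloxiran-2-yl]-7-methylnona-2,6-dienoate | COC(=O)/C=C(/CC/C=C(\C)CC[C@H]1O[C@@]1(C)CO[Si](C)(C)C(C)(C)C)O[Si](C)(C)C(C)(C)C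
F4 | step 14 | 8-hydroxy-8-(trimethylsilylmethyl) adduct of 22 (C8 epimers) | C[Si](C)(C)CC1(O)CC[C@@H]2[C@](C)(CO3)[C@H](OC3(C)C)CC[C@@]2(C)[C@@H]1C/C=C1/C(=O)OC[C@H]1O[Si](CC)(CC)CC
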